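Time can be taken out of the comparison of the two routes from Zb by dividing one rate by the other.

| setting | delta | gamma | theta | eta | violet | grey | ochre | teal |
|---|---|---|---|---|---|---|---|---|
| Zb | 0.037 M | 0.018 M | 0.074 M | 0.037 M | 0.037 M | 0.037 M | 0.037 M | 0.037 M (fed, over 24.0 h) |
| Za | 0.1 mol% | 0.1 mol% | 0.1 mol% | 0.15 mol% | 0.1 mol% | 0.1 mol% | 0.1 mol% | 0.1 mol% |
| remark | run made earlier | run made earlier | run made earlier | run made earlier | a single well-mixed tank run continuously and read at steady state, 30 h in it on average | a single well-mixed tank run continuously and read at steady state, 150 h in it on average | a closed flask charged with all of it at once and left for 30 h | a stirred flask in which Zb is dosed at a steady rate over 24.0 h without added volume, worked up at 30 h |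
| time |  |  |  |  |  |  | 30 h | 30 h |

| run | time / h | Zc / % | Zd / % | Zb / % |
|---|---|---|---|---|
| delta | 4.00 | 15 | 17 | 71 |
| delta | 10.0 | 24 | 32 | 44 |
| delta | 20.0 | 28 | 48 | 27 |
| delta | 30.0 | 28 | 58 | 14 |
| gamma | 5.00 | 6 | 23 | 73 |
| gamma | 12.0 | 8 | 40 | 51 |
| gamma | 25.0 | 10 | 64 | 29 |
| gamma | 40.0 | 13 | 76 | 15 |
| theta | 3.00 | 24 | 9 | 62 |
| theta | 6.00 | 30 | 17 | 50 |
| theta | 15.0 | 33 | 35 | 32 |
| theta | 40.0 | 32 | 60 | 12 |
| eta | 10.0 | 29 | 29 | 44 |
| eta | 20.0 | 31 | 42 | 26 |
| eta | 25.0 | 32 | 51 | 18 |
| eta | 40.0 | 31 | 60 | 12 |

(scatter of a reading: 1.5 percentage points)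

- the stated concentrations are those of everything mixed, before any reaction; amounts are the same in each set-up
- the numbers in the tables scatter with a standard deviation of 1.5 percentage points
- the feed brings no volume worth counting
- the earlier runs were made in a closed, stirred flask
- the share counts what is present at the end, not what went on to other products

- the set-up with the highest share of Zc in all that became Zc or Zd, at the outlet or at the end ("none" if the first two lie within 2 percentage points) (violet / grey / ochre / teal / none)
- share of Zc in all that became Zc or Zd, at the outlet or at the end, violet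
- share of Zc in all that became Zc or Zd, at the outlet or at the end, grey
- share of Zc in all that became Zc or Zd, at the outlet or at the end, ochre
- share of Zc in all that became Zc or Zd, at the outlet or at the end, teal

*What do you carry from flask to flask?* The split: Zc formed per Zd formed at a given moment, the rate into Zc over the rate into Zd, usually called the instantaneous selectivity. The share asked for counts running totals, Zc over Zc plus Zd, so it is an average over what formed, and it equals split/(1 + split) for a split that holds steady. Gamma's first reading, Zc over Zd so far, gives an early split of 0.261.

*Does it move?* Yes. The first readings give 0.882 in delta and 2.67 in theta, and theta has twice delta's cZb and, since Za is charged in mol% on Zb, twice its cZa, so it climbs when the two rise together. At 10.0 h, eta reads 1.00 against delta's 0.750 with the same cZb charged, so more cZa by itself raises it.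

*Then dosing starves teal of Zb, and its split is tiny?* I reckon not. Gamma's Zb falls to 15% in 40.0 h, which reads as a loss constant of 0.0474 h⁻¹. Steady dosing against that loss leaves 59.7% of the charge at the end of dosing, counting no loss to Zc. That is 0.0221 M, more than gamma's charge. Teal's cZa is also twice gamma's, and if the split keeps roughly in step with cZa, as eta suggests, teal's split near the end of dosing should be about 0.522, a momentary share of 34.3%. Earlier in the dosing cZb stands lower, so I take gamma's early share, 20.7%, as my low end for teal's running share.

*But Zc stalls in delta. Isn't Za dead by then?* Not on a plain clock, I think: gamma's Zc still reads 10% at 25.0 h and 13% at 40.0 h, though that step is close to the scatter. Ochre has delta's charge, and delta's last reading gives a share of 32.6%, so I keep ochre ahead of teal.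

The forecast named ochre and gave 13% for violet, 2% for grey, 33% for ochre and 7% for teal, saying “Dosing also keeps Zb low while the enzyme decays”, so on teal it stands below my range.

The flasks give 14.3% for violet, 2.59% for grey, 30.1% for ochre and 24.9% for teal, and the best is ochre.

    Zb + Za → Zc + Za, rate k1*[Zb]^2.5*[Za]/(1 + ([Zb]/Kh1)^2.5) (41.0 mM, k = 4.40 × 10⁵ L²·⁵ mol⁻²·⁵ h⁻¹)
    Za + Zc → Ze (k = 22.0 L mol⁻¹ h⁻¹)
    Zb → Zd (k = 0.0470 h⁻¹)

In teal the half-life of Zb by its passing into Zd alone, 15 h, is shorter than the dosing time of 24.0 h, and Zd stands at 47.9% of the Zb charged at the end. Teal's share means 0.332 of Zc per Zd in the totals at the end, above gamma's early 0.261, which puts teal's Zc at 15.9% of the charge. Violet, the tank, has 0.167 of Zc per Zd at the outlet, below 0.261 and half of teal's.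

(Readings and results are calculated on assumed constants; scatter was added.)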